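The numbers of this flask were set for the occasion; the run is a simulation.

The constants are given at 100 °C, the temperature of winter, while midnight runs at 125 °C on the same charges.

    starting material + coupling partner → open intermediate (k1 = 0.22 L mol⁻¹ min⁻¹, Ea1 = 79.0 kJ mol⁻¹)
    open intermediate ⇌ target (K2 = 1.3, k2 = 0.78 min⁻¹, Ea2 = 103 kJ mol⁻¹, ΔH2 = −90.0 kJ mol⁻¹)
    open intermediate + capture agent → trapped intermediate (k3 = 0.12 L mol⁻¹ min⁻¹, Ea3 = 73.0 kJ mol⁻¹)
    open intermediate → side product (k4 = 0.0090 min⁻¹, Ea4 = 127 kJ mol⁻¹)
    (constants at 100 °C)

| flask | starting material | coupling partner | capture agent | temperature | time |
|---|---|---|---|---|---|
| midnight | 0.40 M | 0.480 M | 0.0200 M | 125 °C | 1.0 h |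
| winter | 0.40 M | 0.480 M | 0.0200 M | 100 °C | 1.0 h |
- which of these there is most of at the end, counted by the starting material in it, midnight (trapped intermediate / side product / starting material / open intermediate / target)
- which of these there is most of at the end, counted by the starting material in it, winter (trapped intermediate / side product / starting material / open intermediate / target)
- amount of the one of these that there is most of at the end, in percent of the starting material charged, midnight
- amount of the one of these that there is most of at the end, in percent of the starting material charged, winter
- constants are those at 100 °C; use the activation energies and enthalpies for any other temperature

Capture and leak both consume the open intermediate, so dividing their rates cancels c(open intermediate). The fraction of capture agent left at constant temperature is therefore exp(−S·c(side product)), where S is the capture ratio, the capture constant over the leak constant (a selectivity factor). We reckon it at 4.47 L mol⁻¹ for midnight, smaller than the 13.3 L mol⁻¹ for winter.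

In midnight, open intermediate and target relax within 0.0192 min, far shorter than the 1.0 h, with an equilibrium constant of 0.210. The pair then drains with a half-life of 7.13 min, shorter than the hour, so we count midnight's starting material as ending in side product or trapped intermediate. Taking c(side product) as 0.380 M leaves 18.3 % of the capture agent, which gives 4.09 % trapped intermediate and 95.9 % side product.

In winter, the leak's half-life of 1.3 h is longer than the 1.0 h, so we expect target to lead, but we commit to no amount.

The forecast gave side product at 95 % for midnight and target at 41 % for winter, reasoning that “nearly everything drains to side product within the hour” at the higher temperature.

The simulation gives side product at 95.2 % for midnight and target at 41.7 % for winter.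

Our midnight figure stands 0.70 percentage points higher, and open intermediate, target and starting material together still hold 0.732 % in midnight. Putting midnight's simulated side product into the rule gives 18.2 % of the capture agent left, and that flask holds 18 %. The neighbour flask is midnight with 0.19 M of coupling partner, which is the limiting reagent, with 0 % left at 1.00 h. The same reckoning, now on that charge, gives 44.8 % side product and 44.9 % of the capture agent left. The neighbour flask holds 44.6 % side product and 45 % of its capture agent.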